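Ring C is cut at the two bonds it shares with ring A, O1–C8a and C4–C4a, which lie ortho to each other. One fluoride-triggered operation turns a ring A silyl triflate into the C4a–C8a aryne, adds the primary alkoxide of a chiral ester at C8a and lets the C4a anion close ring C on the ester carbonyl (C4). The step exploits the C5 oxygen beside C4a, which fixes the sense of addition, and the hydrogen-free C3, whose R configuration is set earlier by rhodium-catalysed arylation of a pyruvate and cannot scramble. The ester partner is an ethyl (R)-2,3-dihydroxy-2-arylpropanoate, used as its proton-free dialkoxide.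

Key step: step 13

Abbreviations: MOM = methoxymethyl; prenyl = 3-methylbut-2-en-1-yl; Ar = 2-methoxy-4-(methoxymethoxy)-3-prenylphenyl; chromanone atoms are O1, C2, C3, C4, C4a, C5–C8, C8a.

Design remark: the tertiary C3 hydroxyl is carried unprotected and the diol enters the key step as its dialkoxide. No O–H proton can then quench the C4a anion, and the doubly charged species has no retro-aldol exit (the leaving group would be an enediolate). No hindered tertiary alcohol has to be protected, and only three aryl MOM ethers remain for the last step.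

Assumption: in step 11 the ligand antipode that gives the R carbinol is chosen in a pilot run, and the configuration is checked on a crystalline derivative.

Step 1
Reactants: 1 phloroglucinol
Product: 2 3,5-bis(methoxymethoxy)phenol
Conditions: MOMCl (2.0 equiv), i-Pr2NEt, THF/DMF, 0 → 23 °C
Reagents that add atoms: chloromethyl methyl ether, COCCl
Why: Williamson-type O-alkylation of the threefold symmetric triol with two equivalents of MOMCl should give the bis-ether as the main fraction of a statistical mixture that is separable on silica, a loss that is acceptable on the cheapest material of the route.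

Step 2
Reactants: 2 3,5-bis(methoxymethoxy)phenol
Product: 3 [3,5-bis(methoxymethoxy)phenoxy]triisopropylsilane
Conditions: TIPSCl, imidazole, DMF, 23 °C
Reagents that add atoms: chlorotriisopropylsilane, CC(C)[Si](Cl)(C(C)C)C(C)C
Why: O-silylation of the remaining phenol with a bulky, non-coordinating group marks the oxygen that will become the triflate and shields its two ortho positions from the base used next.

Step 3
Reactants: 3 [3,5-bis(methoxymethoxy)phenoxy]triisopropylsilane; 4 prenyl bromide
Product: 6 [3,5-bis(methoxymethoxy)-4-prenylphenoxy]triisopropylsilane, via aryllithium 5 (not isolated)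
Conditions: n-BuLi, THF, 0 °C; then 4, −78 → 23 °C
Reagents that add atoms: none
Why: Directed ortho-metalation should occur only at the carbon flanked by both MOM ethers (two chelating acetal oxygens against a silyl ether that does not direct), and the aryllithium is then alkylated by SN2 attack on the primary allylic bromide.

Step 4
Reactants: 6 [3,5-bis(methoxymethoxy)-4-prenylphenoxy]triisopropylsilane
Product: 7 3,5-bis(methoxymethoxy)-4-prenylphenol
Conditions: TBAF, THF, 0 °C; AcOH
Reagents that add atoms: none
Why: Fluoride cleavage of the aryl silyl ether (desilylation) frees the phenol para to the prenyl group while the MOM ethers and the alkene are inert.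

Step 5
Reactants: 7 3,5-bis(methoxymethoxy)-4-prenylphenol
Product: 8 2-bromo-3,5-bis(methoxymethoxy)-4-prenylphenol
Conditions: NBS (1.0 equiv), CH2Cl2, −78 °C
Reagents that add atoms: N-bromosuccinimide, O=C1CCC(=O)N1Br
Why: Electrophilic aromatic bromination of a phenol activated by three oxygen substituents should be far faster at −78 °C than attack of NBS on the trisubstituted alkene, and the two open ring positions are equivalent, so one equivalent should give a single monobromide.

Step 6
Reactants: 8 2-bromo-3,5-bis(methoxymethoxy)-4-prenylphenol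
Product: 12 3,5-bis(methoxymethoxy)-4-prenyl-2-(trimethylsilyl)phenyl trifluoromethanesulfonate, via trimethylsilyl ether 9 (not isolated), via aryllithium 10 (not isolated), via lithium phenolate 11 (not isolated)
Conditions: HMDS, THF, 65 °C, evaporate; n-BuLi, THF, −100 → −78 °C; Tf2O, −100 → −78 °C
Reagents that add atoms: hexamethyldisilazane, C[Si](C)(C)N[Si](C)(C)C; trifluoromethanesulfonic anhydride, O=S(=O)(OS(=O)(=O)C(F)(F)F)C(F)(F)F
Why: This is the standard one-flask route to ortho-silylaryl triflates, namely O-silylation, bromine–lithium exchange (faster than any deprotonation at −100 °C), 1,3 O→C silyl shift (retro-Brook rearrangement) and O-triflation of the resulting phenolate.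

Step 7
Reactants: 13 4-bromo-3-methoxyphenol
Product: 14 1-bromo-2-methoxy-4-(methoxymethoxy)benzene
Conditions: MOMCl, i-Pr2NEt, CH2Cl2, 0 → 23 °C
Reagents that add atoms: chloromethyl methyl ether, COCCl
Why: Williamson-type protection of the phenol as its MOM ether, which also serves as the stronger of the two directing groups in the next step.

Step 8
Reactants: 14 1-bromo-2-methoxy-4-(methoxymethoxy)benzene; 4 prenyl bromide
Product: 16 1-bromo-2-methoxy-4-(methoxymethoxy)-3-prenylbenzene, via aryllithium 15 (not isolated)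
Conditions: lithium 2,2,6,6-tetramethylpiperidide (LiTMP, from 2,2,6,6-tetramethylpiperidine and n-BuLi), THF, −78 °C; then 4, −78 → 0 °C
Reagents that add atoms: none
Why: Directed ortho-metalation with a hindered lithium amide removes the most acidic ring hydrogen, the one between the methoxy and MOM-oxy groups, without halogen–lithium exchange at C–Br (the lithiated carbon is meta to bromine, so no aryne can form), and the aryllithium is alkylated by SN2 attack on the allylic bromide.

Step 9
Reactants: 16 1-bromo-2-methoxy-4-(methoxymethoxy)-3-prenylbenzene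
Product: 18 [2-methoxy-4-(methoxymethoxy)-3-prenylphenyl]boronic acid, via aryllithium 17 (not isolated)
Conditions: n-BuLi, THF, −78 °C; B(OiPr)3, −78 → 0 °C; aq. AcOH (pH 6)
Reagents that add atoms: triisopropyl borate, CC(C)OB(OC(C)C)OC(C)C; water, O
Why: Bromine–lithium exchange at −78 °C followed by borylation of the aryllithium with a trialkyl borate and mild hydrolysis should give the boronic acid regiospecifically at the former C–Br carbon.

Step 10
Reactants: 19 ethyl bromopyruvate
Product: 20 ethyl 3-(benzoyloxy)-2-oxopropanoate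
Conditions: PhCO2Na, NaI (cat.), acetone, 23 °C
Reagents that add atoms: sodium benzoate, [Na+].[O-]C(=O)c1ccccc1
Why: SN2 displacement of the activated α-bromo ketone by benzoate gives the acyloxy pyruvate, the benzoate serving as a base-removable mask for the future O1.

Step 11
Reactants: 18 [2-methoxy-4-(methoxymethoxy)-3-prenylphenyl]boronic acid; 20 ethyl 3-(benzoyloxy)-2-oxopropanoate
Product: 21 ethyl (R)-3-(benzoyloxy)-2-hydroxy-2-Ar-propanoate
Conditions: [RhCl(C2H4)2]2 (2.5 mol%), chiral N-tert-butanesulfinyl sulfur–olefin ligand (6 mol%), K3PO4 (0.5 equiv), toluene/H2O (10:1), 23 °C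
Reagents that add atoms: none
Why: Rhodium-catalysed enantioselective 1,2-addition of an arylboronic acid to an α-ketoester, in which transmetalation gives an aryl–rhodium species that inserts the activated ketone and the chiral sulfur–olefin ligand decides which carbonyl face is arylated, setting the future C3 stereocentre as R.

Step 12
Reactants: 21 ethyl (R)-3-(benzoyloxy)-2-hydroxy-2-Ar-propanoate
Product: 22 ethyl (R)-2,3-dihydroxy-2-Ar-propanoate
Conditions: K2CO3 (0.3 equiv), EtOH, 0 → 23 °C
Reagents that add atoms: none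
Why: Carbonate-catalysed ethanolysis (transesterification) removes the benzoate as ethyl benzoate while the ethyl ester only exchanges with the solvent, and the fully substituted carbinol carbon cannot epimerise.

Step 13
Reactants: 22 ethyl (R)-2,3-dihydroxy-2-Ar-propanoate; 12 3,5-bis(methoxymethoxy)-4-prenyl-2-(trimethylsilyl)phenyl trifluoromethanesulfonate
Product: 25 (R)-3-hydroxy-3-Ar-5,7-bis(methoxymethoxy)-6-prenylchroman-4-one, via disodium dialkoxide 23 (not isolated), via aryne 24 (not isolated)
Conditions: NaH (2.1 equiv), THF, 0 °C; then 12 (1.2 equiv), KF, 18-crown-6, 0 → 23 °C; AcOH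
Reagents that add atoms: none
Why: Proposed new method: NaH converts 22 into dialkoxide 23 with loss of hydrogen, desilylation of 12 by fluoride with loss of triflate then releases aryne 24, whose triple bond joins the future C4a and C8a, the primary alkoxide adds at C8a and the C4a anion attacks the ester carbonyl and expels ethoxide to give the C4 ketone. Its nearest precedent is the one-pot xanthone synthesis from ortho-silylaryl triflates and salicylates under fluoride, with its sulfur and nitrogen analogues; what has not been shown is an aliphatic alkoxide–ester partner. Ring C closes by 6-exo-trig acyl substitution, helped by the fully substituted C3. No stereocentre is created; C3 is fully substituted and none of its four bonds is made or broken, so the R configuration from step 11 passes through unchanged. Regioselectivity is needed and comes from the C5 MOM-oxy group, whose inductive pull makes C8a the electrophilic aryne terminus and leaves the charge at C4a beside it; preference for the primary over the tertiary alkoxide comes from steric shielding of the latter, and acyl capture over protonation from the absence of any acidic hydrogen in THF.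

Step 14
Reactants: 25 (R)-3-hydroxy-3-Ar-5,7-bis(methoxymethoxy)-6-prenylchroman-4-one
Product: 26 CNP0157505.1, (R)-3,5,7-trihydroxy-3-(4-hydroxy-2-methoxy-3-prenylphenyl)-6-prenylchroman-4-one
Conditions: HCl (2 M aq.), MeOH, 40 °C
Reagents that add atoms: none
Why: Acid-catalysed acetal exchange with methanol cleaves the three aryl MOM ethers under conditions mild enough to leave the prenyl groups (no chroman formation), the aryl methyl ether and the tertiary C3 carbinol, whose configuration is untouched.

Compound list
1 | phloroglucinol | Oc1cc(O)cc(O)c1 | starting material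
2 | 3,5-bis(methoxymethoxy)phenol | COCOc1cc(O)cc(OCOC)c1 | intermediate
3 | [3,5-bis(methoxymethoxy)phenoxy]triisopropylsilane | COCOc1cc(OCOC)cc(O[Si](C(C)C)(C(C)C)C(C)C)c1 | intermediate
4 | prenyl bromide (1-bromo-3-methylbut-2-ene) | CC(C)=CCBr | starting material
5 | [2,6-bis(methoxymethoxy)-4-(triisopropylsilyloxy)phenyl]lithium | [Li]c1c(OCOC)cc(O[Si](C(C)C)(C(C)C)C(C)C)cc1OCOC | intermediate
6 | [3,5-bis(methoxymethoxy)-4-(3-methylbut-2-en-1-yl)phenoxy]triisopropylsilane | CC(C)=CCc1c(OCOC)cc(O[Si](C(C)C)(C(C)C)C(C)C)cc1OCOC | intermediate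
7 | 3,5-bis(methoxymethoxy)-4-(3-methylbut-2-en-1-yl)phenol | CC(C)=CCc1c(OCOC)cc(O)cc1OCOC | intermediate
8 | 2-bromo-3,5-bis(methoxymethoxy)-4-(3-methylbut-2-en-1-yl)phenol | CC(C)=CCc1c(OCOC)cc(O)c(Br)c1OCOC | intermediate
9 | [2-bromo-3,5-bis(methoxymethoxy)-4-(3-methylbut-2-en-1-yl)phenoxy]trimethylsilane | CC(C)=CCc1c(OCOC)cc(O[Si](C)(C)C)c(Br)c1OCOC | intermediate
10 | [2,4-bis(methoxymethoxy)-3-(3-methylbut-2-en-1-yl)-6-(trimethylsilyloxy)phenyl]lithium | CC(C)=CCc1c(OCOC)cc(O[Si](C)(C)C)c([Li])c1OCOC | intermediate
11 | lithium 3,5-bis(methoxymethoxy)-4-(3-methylbut-2-en-1-yl)-2-(trimethylsilyl)phenolate | [Li+].[O-]c1cc(OCOC)c(CC=C(C)C)c(OCOC)c1[Si](C)(C)C | intermediate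
12 | 3,5-bis(methoxymethoxy)-4-(3-methylbut-2-en-1-yl)-2-(trimethylsilyl)phenyl trifluoromethanesulfonate | C[Si](C)(C)c1c(OS(=O)(=O)C(F)(F)F)cc(OCOC)c(CC=C(C)C)c1OCOC | intermediate
13 | 4-bromo-3-methoxyphenol | COc1cc(O)ccc1Br | starting material
14 | 1-bromo-2-methoxy-4-(methoxymethoxy)benzene | COCOc1ccc(Br)c(OC)c1 | intermediate
15 | [3-bromo-2-methoxy-6-(methoxymethoxy)phenyl]lithium | COc1c(Br)ccc(OCOC)c1[Li] | intermediate
16 | 1-bromo-2-methoxy-4-(methoxymethoxy)-3-(3-methylbut-2-en-1-yl)benzene | COc1c(Br)ccc(OCOC)c1CC=C(C)C | intermediate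
17 | [2-methoxy-4-(methoxymethoxy)-3-(3-methylbut-2-en-1-yl)phenyl]lithium | COc1c([Li])ccc(OCOC)c1CC=C(C)C | intermediate
18 | [2-methoxy-4-(methoxymethoxy)-3-(3-methylbut-2-en-1-yl)phenyl]boronic acid | COc1c(B(O)O)ccc(OCOC)c1CC=C(C)C | intermediate
19 | ethyl bromopyruvate | CCOC(=O)C(=O)CBr | starting material
20 | ethyl 3-(benzoyloxy)-2-oxopropanoate | CCOC(=O)C(=O)COC(=O)c1ccccc1 | intermediate
21 | ethyl (R)-3-(benzoyloxy)-2-hydroxy-2-[2-methoxy-4-(methoxymethoxy)-3-(3-methylbut-2-en-1-yl)phenyl]propanoate | COc1c([C@@](C(=O)OCC)(O)COC(=O)c2ccccc2)ccc(OCOC)c1CC=C(C)C | intermediate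
22 | ethyl (R)-2,3-dihydroxy-2-[2-methoxy-4-(methoxymethoxy)-3-(3-methylbut-2-en-1-yl)phenyl]propanoate | COc1c([C@@](C(=O)OCC)(O)CO)ccc(OCOC)c1CC=C(C)C | intermediate
23 | disodium (R)-3-ethoxy-2-[2-methoxy-4-(methoxymethoxy)-3-(3-methylbut-2-en-1-yl)phenyl]-3-oxopropane-1,2-bis(olate) | COc1c([C@@](C(=O)OCC)([O-])C[O-])ccc(OCOC)c1CC=C(C)C.[Na+].[Na+] | intermediate
24 | 3,5-bis(methoxymethoxy)-4-(3-methylbut-2-en-1-yl)-1,2-didehydrobenzene | COCOC1=C(CC=C(C)C)C(OCOC)=CC#C1 | intermediate
25 | (R)-3-hydroxy-3-[2-methoxy-4-(methoxymethoxy)-3-(3-methylbut-2-en-1-yl)phenyl]-5,7-bis(methoxymethoxy)-6-(3-methylbut-2-en-1-yl)chroman-4-one | COc1c([C@@]2(O)COc3cc(OCOC)c(CC=C(C)C)c(OCOC)c3C2=O)ccc(OCOC)c1CC=C(C)C | intermediate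
26 | (R)-3,5,7-trihydroxy-3-[4-hydroxy-2-methoxy-3-(3-methylbut-2-en-1-yl)phenyl]-6-(3-methylbut-2-en-1-yl)chroman-4-one | COc1c([C@@]2(O)COc3cc(O)c(CC=C(C)C)c(O)c3C2=O)ccc(O)c1CC=C(C)C | target

Total steps: 14. Longest linear sequence: 8 steps (steps 1 to 6, then 13 and 14).

Steps most likely to fail

Step 13 (Proposed new method). The dialkoxide may be consumed before the aryne is released, by triflyl transfer from 12 or by intermolecular transesterification. The tertiary alkoxide may compete in the addition. The C4a anion may also be protonated by adventitious water before it reaches the ester, which would stop the sequence at an open-chain aryl ether. The fallback sets out from 22 and 8 and returns at 25, using only known reaction types. Tosylation of the primary hydroxyl of 22 (TsCl, pyridine, 0 °C) would give ethyl (R)-2-hydroxy-2-Ar-3-(tosyloxy)propanoate F1. With K2CO3 in DMF this should close to the glycidic ester ethyl (R)-2-Ar-oxirane-2-carboxylate F2, which the potassium phenolate of bromophenol 8 opens at its CH2 terminus in the same flask (60 °C). That gives the aryl ether ethyl (R)-3-[2-bromo-3,5-bis(methoxymethoxy)-4-prenylphenoxy]-2-hydroxy-2-Ar-propanoate F3. Treatment with n-BuLi (2.2 equiv, THF, −100 °C) would deprotonate the hydroxyl and exchange bromine for lithium to give the dilithio species F4, whose aryllithium closes ring C on the ester (Parham cyclisation) to give 25. The bond from the stereocentre to oxygen is never broken, so the configuration is retained.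

Step 11. Insertion may be slow with the ortho-substituted boronic acid, so that protodeboronation and enolisation of the ketoester take over, or face selection may be poor. The fallback sets out from 16 and 20 and returns at 22 by classical resolution. Aryllithium 17 (from 16 and n-BuLi) would be transmetalated with MgBr2·OEt2 to [2-methoxy-4-(methoxymethoxy)-3-prenylphenyl]magnesium bromide F5 and added to 20 at −78 °C to give racemic ethyl 3-(benzoyloxy)-2-hydroxy-2-Ar-propanoate F6. Ethanolysis (K2CO3, EtOH) would give the racemic diol F7. Esterification of its primary hydroxyl with (S)-2-methoxy-2-phenylacetic acid (DCC, DMAP cat., CH2Cl2, 0 °C) would give two diastereomers, separable by chromatography or crystallisation: the ester with the R carbinol F8 and the ester with the S carbinol F9. Ethanolysis of F8 (K2CO3, EtOH) returns 22.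

Step 5. Bromine may add to or substitute at the prenyl group, or the ring may be brominated twice. The fallback sets out from 7 and returns at 12, replacing electrophilic substitution by directed metalation. Carbamoylation of 7 (ClCONEt2, K2CO3, MeCN, 80 °C) would give 3,5-bis(methoxymethoxy)-4-prenylphenyl N,N-diethylcarbamate F10. Carbamate-directed ortho-lithiation (s-BuLi, TMEDA, THF, −78 °C) between the carbamate and a MOM ether would give the aryllithium F11, which TMSCl silylates to the ortho-silyl carbamate F12. LiAlH4 (THF, 0 → 23 °C) would cleave the carbamate to 3,5-bis(methoxymethoxy)-4-prenyl-2-(trimethylsilyl)phenol F13, and Tf2O with pyridine (CH2Cl2, −78 → 0 °C) would give 12.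

Further compounds
F1 | step 13 | ethyl (R)-2-hydroxy-2-[2-methoxy-4-(methoxymethoxy)-3-(3-methylbut-2-en-1-yl)phenyl]-3-(tosyloxy)propanoate | COc1c([C@@](C(=O)OCC)(O)COS(=O)(=O)c2ccc(C)cc2)ccc(OCOC)c1CC=C(C)C
F2 | step 13 | ethyl (R)-2-[2-methoxy-4-(methoxymethoxy)-3-(3-methylbut-2-en-1-yl)phenyl]oxirane-2-carboxylate | COc1c([C@@]2(C(=O)OCC)OC2)ccc(OCOC)c1CC=C(C)C
F3 | step 13 | ethyl (R)-3-[2-bromo-3,5-bis(methoxymethoxy)-4-(3-methylbut-2-en-1-yl)phenoxy]-2-hydroxy-2-[2-methoxy-4-(methoxymethoxy)-3-(3-methylbut-2-en-1-yl)phenyl]propanoate | COc1c([C@@](C(=O)OCC)(O)COc2cc(OCOC)c(CC=C(C)C)c(OCOC)c2Br)ccc(OCOC)c1CC=C(C)C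
F4 | step 13 | dilithio species of F3 (lithium alkoxide, aryllithium at the former C–Br carbon) | COc1c([C@@](C(=O)OCC)(O[Li])COc2cc(OCOC)c(CC=C(C)C)c(OCOC)c2[Li])ccc(OCOC)c1CC=C(C)C
F5 | step 11 | [2-methoxy-4-(methoxymethoxy)-3-(3-methylbut-2-en-1-yl)phenyl]magnesium bromide | COc1c([Mg]Br)ccc(OCOC)c1CC=C(C)C
F6 | step 11 | racemic ethyl 3-(benzoyloxy)-2-hydroxy-2-[2-methoxy-4-(methoxymethoxy)-3-(3-methylbut-2-en-1-yl)phenyl]propanoate | COc1c(C(C(=O)OCC)(O)COC(=O)c2ccccc2)ccc(OCOC)c1CC=C(C)C
F7 | step 11 | racemic ethyl 2,3-dihydroxy-2-[2-methoxy-4-(methoxymethoxy)-3-(3-methylbut-2-en-1-yl)phenyl]propanoate | COc1c(C(C(=O)OCC)(O)CO)ccc(OCOC)c1CC=C(C)C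
F8 | step 11 | ethyl (R)-2-hydroxy-3-{[(S)-2-methoxy-2-phenylacetyl]oxy}-2-[2-methoxy-4-(methoxymethoxy)-3-(3-methylbut-2-en-1-yl)phenyl]propanoate | COc1c([C@@](C(=O)OCC)(O)COC(=O)[C@@H](OC)c2ccccc2)ccc(OCOC)c1CC=C(C)C
F9 | step 11 | ethyl (S)-2-hydroxy-3-{[(S)-2-methoxy-2-phenylacetyl]oxy}-2-[2-methoxy-4-(methoxymethoxy)-3-(3-methylbut-2-en-1-yl)phenyl]propanoate | COc1c([C@](C(=O)OCC)(O)COC(=O)[C@@H](OC)c2ccccc2)ccc(OCOC)c1CC=C(C)C
F10 | step 5 | 3,5-bis(methoxymethoxy)-4-(3-methylbut-2-en-1-yl)phenyl N,N-diethylcarbamate | CCN(CC)C(=O)Oc1cc(OCOC)c(CC=C(C)C)c(OCOC)c1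
F11 | step 5 | {6-[(diethylcarbamoyl)oxy]-2,4-bis(methoxymethoxy)-3-(3-methylbut-2-en-1-yl)phenyl}lithium | CCN(CC)C(=O)Oc1cc(OCOC)c(CC=C(C)C)c(OCOC)c1[Li]
F12 | step 5 | 3,5-bis(methoxymethoxy)-4-(3-methylbut-2-en-1-yl)-2-(trimethylsilyl)phenyl N,N-diethylcarbamate | CCN(CC)C(=O)Oc1cc(OCOC)c(CC=C(C)C)c(OCOC)c1[Si](C)(C)C
F13 | step 5 | 3,5-bis(methoxymethoxy)-4-(3-methylbut-2-en-1-yl)-2-(trimethylsilyl)phenol | Oc1cc(OCOC)c(CC=C(C)C)c(OCOC)c1[Si](C)(C)C
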